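**Strategy.** The route rests on disconnecting the C3–C4 bond of the pyranone ring (ring B) together with C4–C4a, which traces C4 back to carbon monoxide and C3 back to a methyl group. C2 carries two one-carbon substituents, its methyl group and the ring methylene C3. The precursor hides both as the enantiotopic methyl groups of an achiral aryl tert-alkyl ether, bromide 6, made from geranylacetone in two steps. In the key step a chiral palladium catalyst takes up CO, palladates one of these methyl groups and closes ring B by C3–C4 bond formation. This creates the ketone and the only stereocentre, C2, in one operation.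

Key step: step 3

Assumption: tert-butyl 3-bromo-4-fluorobenzoate is taken as a catalogue compound, and since the sense of induction of the chiral ligand in step 3 cannot be predicted, the ligand enantiomer that palladates the pro-R methyl group is the one to be used (written here as R,R).

Step 1
Reactants: 1 geranylacetone [(5E)-6,10-dimethylundeca-5,9-dien-2-one]
Product: 3 (5E)-2,6,10-trimethylundeca-5,9-dien-2-ol, via bromomagnesium alkoxide 2 (not isolated)
Conditions: MeMgBr (1.3 equiv), THF, 0 °C to rt; then aq. NH4Cl
Reagents that add atoms: methylmagnesium bromide, C[Mg]Br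
Why: Grignard 1,2-addition to the methyl ketone should give the tertiary carbinol, whose two methyl groups are equivalent so that no stereocentre arises, and the isolated trisubstituted alkenes are inert.

Step 2
Reactants: 3 (5E)-2,6,10-trimethylundeca-5,9-dien-2-ol; 4 tert-butyl 3-bromo-4-fluorobenzoate
Product: 6 tert-butyl 3-bromo-4-{[(5E)-2,6,10-trimethylundeca-5,9-dien-2-yl]oxy}benzoate, via potassium alkoxide 5 (not isolated)
Conditions: KN(SiMe3)2 (1.0 equiv), THF, 0 °C; then 4, THF/DMF, 0 °C to rt
Reagents that add atoms: none
Why: Nucleophilic aromatic substitution (addition–elimination) of the potassium tert-alkoxide on the fluoride, activated by the para ester and the ortho bromine, should give the aryl tert-alkyl ether, while the tert-butyl ester resists acyl transfer and the C–Br bond is untouched.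

Step 3
Reactants: 6 tert-butyl 3-bromo-4-{[(5E)-2,6,10-trimethylundeca-5,9-dien-2-yl]oxy}benzoate
Product: 9 tert-butyl (2S)-2-[(3E)-4,8-dimethylnona-3,7-dien-1-yl]-2-methyl-4-oxochromane-6-carboxylate, via aroylpalladium pivalate 7 (not isolated), via acylpalladacycle 8 (not isolated)
Conditions: Pd2(dba)3 (2.5 mol %), (R,R)-TADDOL-derived N,N-dimethylphosphoramidite (10 mol %), CsOPiv (1.5 equiv), CO (1 atm), mesitylene, 110 °C
Reagents that add atoms: carbon monoxide, [C-]#[O+]
Why: Proposed new method: oxidative addition of the zerovalent palladium–phosphoramidite complex into the C–Br bond, CO insertion and bromide/pivalate exchange should give aroylpalladium pivalate 7, which cleaves a C–H bond of one of the two enantiotopic methyl groups by concerted metalation–deprotonation to give acylpalladacycle 8, and C(acyl)–C(sp3) reductive elimination then forms the C3–C4 bond and returns zerovalent palladium. The closest known reaction types are the palladium/pivalate-catalysed intramolecular alkane arylation of 2-bromoaryl tert-alkyl ethers to 2,2-dialkyl-2,3-dihydrobenzofurans, the C(sp3)–H carbamoylation of carbamoyl chlorides to β-lactams under CO and the enantioselective methyl C–H arylations on zerovalent palladium with chiral ligands, but a carbonylative C(sp3)–H acylation that makes a ketone from an aryl ether has not been shown. Ring B closes by reductive elimination from the seven-membered palladacycle 8, which amounts to a six-membered ring closure at C3–C4 with C4 supplied by CO. C2 becomes the stereocentre without any bond to it being made or broken: the chiral ligand together with the bound pivalate must direct the palladation to the pro-R methyl group, and this C–H cleavage is expected to be irreversible and enantio-determining. The step needs methyl over methylene selectivity, which the strong preference of carboxylate-assisted palladation for primary C–H bonds should secure (the chain CH2 on C2 would give the same ring size but is secondary), and acylation over direct arylation to the dihydrobenzofuran, which the CO atmosphere should secure by converting arylpalladium into aroylpalladium before C–H cleavage. The trisubstituted alkenes of the side chain insert poorly and would require large rings, and the tert-butyl ester is inert to pivalate at this temperature.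

Step 4
Reactants: 9 tert-butyl (2S)-2-[(3E)-4,8-dimethylnona-3,7-dien-1-yl]-2-methyl-4-oxochromane-6-carboxylate
Product: 11 (2S)-2-[(3E)-4,8-dimethylnona-3,7-dien-1-yl]-2-methyl-4-oxochromane-6-carboxylic acid (target), via trimethylsilyl ester 10 (not isolated)
Conditions: TMSOTf (1.5 equiv), 2,6-lutidine (3 equiv), CH2Cl2, 0 °C to rt; then aqueous pH 4 buffer
Reagents that add atoms: none
Why: Silyl triflate-mediated cleavage of the tert-butyl ester (loss of isobutene, lutidine as proton sink) should give the trimethylsilyl ester, which is hydrolysed on work-up; the buffered, non-protic and non-basic medium should spare the trisubstituted alkenes and avoid the enolate-driven ring opening that could scramble C2.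

**Compound list**

1 | geranylacetone, (5E)-6,10-dimethylundeca-5,9-dien-2-one | CC(C)=CCC/C(C)=C/CCC(C)=O | starting material
2 | bromomagnesium (5E)-2,6,10-trimethylundeca-5,9-dien-2-olate (not isolated) | CC(C)=CCC/C(C)=C/CCC(C)(C)O[Mg]Br | intermediate
3 | (5E)-2,6,10-trimethylundeca-5,9-dien-2-ol | CC(C)=CCC/C(C)=C/CCC(C)(C)O | intermediate
4 | tert-butyl 3-bromo-4-fluorobenzoate | CC(C)(C)OC(=O)c1ccc(F)c(Br)c1 | starting material
5 | potassium (5E)-2,6,10-trimethylundeca-5,9-dien-2-olate (not isolated) | CC(C)=CCC/C(C)=C/CCC(C)(C)[O-].[K+] | intermediate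
6 | tert-butyl 3-bromo-4-{[(5E)-2,6,10-trimethylundeca-5,9-dien-2-yl]oxy}benzoate | CC(C)=CCC/C(C)=C/CCC(C)(C)Oc1ccc(C(=O)OC(C)(C)C)cc1Br | intermediate
7 | aroylpalladium pivalate of divalent palladium, formed from 6 by oxidative addition, CO insertion and bromide/pivalate exchange (phosphoramidite ligand not drawn; not isolated) | CC(C)=CCC/C(C)=C/CCC(C)(C)Oc1ccc(C(=O)OC(C)(C)C)cc1C(=O)[Pd]OC(=O)C(C)(C)C | intermediate
8 | seven-membered acylpalladacycle of divalent palladium, bound to the future C4 and C3, S at the future C2 (phosphoramidite ligand not drawn; not isolated) | CC(C)=CCC/C(C)=C/CC[C@@]1(C)C[Pd]C(=O)c2cc(C(=O)OC(C)(C)C)ccc2O1 | intermediate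
9 | tert-butyl (2S)-2-[(3E)-4,8-dimethylnona-3,7-dien-1-yl]-2-methyl-4-oxochromane-6-carboxylate | CC(C)=CCC/C(C)=C/CC[C@@]1(C)CC(=O)c2cc(C(=O)OC(C)(C)C)ccc2O1 | intermediate
10 | trimethylsilyl (2S)-2-[(3E)-4,8-dimethylnona-3,7-dien-1-yl]-2-methyl-4-oxochromane-6-carboxylate (not isolated) | CC(C)=CCC/C(C)=C/CC[C@@]1(C)CC(=O)c2cc(C(=O)O[Si](C)(C)C)ccc2O1 | intermediate
11 | (2S)-2-[(3E)-4,8-dimethylnona-3,7-dien-1-yl]-2-methyl-4-oxochromane-6-carboxylic acid | CC(C)=CCC/C(C)=C/CC[C@@]1(C)CC(=O)c2cc(C(=O)O)ccc2O1 | target

Total step count: 4. Longest linear sequence: 4 steps (1 → 3 → 6 → 9 → 11).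

**Steps most likely to fail**

Step 3 (Proposed new method). Palladation of an unactivated methyl group by the aroylpalladium through a seven-membered metallacycle may be too slow. Decarbonylation with direct arylation to the dihydrobenzofuran, or resting of the catalyst as carbonyl complexes, could then take over. Discrimination between the two enantiotopic methyl groups may also be poor. The fallback uses known chemistry, sets out from 1 (with 4) and comes back at 9, closing the same C3–C4 bond:
- Catalytic asymmetric Corey–Chaykovsky epoxidation of 1 (Me3S(O)I/NaH, LaLi3(binaphthoxide)3 catalyst of the appropriate hand, triarylphosphine oxide additive, THF) should give (2S)-2-[(3E)-4,8-dimethylnona-3,7-dien-1-yl]-2-methyloxirane F1.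
- Opening at the CH2 terminus with 4-methoxybenzyl alcohol/NaH (DMF, 80 °C) should give the tertiary alcohol (2S,5E)-1-[(4-methoxyphenyl)methoxy]-2,6,10-trimethylundeca-5,9-dien-2-ol F2.
- Its potassium alkoxide and 4, under the conditions of step 2, should give the aryl ether F3.
- Bromine–magnesium exchange (i-PrMgCl·LiCl, THF, −15 °C) and DMF should give the aldehyde F4.
- DDQ (CH2Cl2/pH 7 buffer) should remove the 4-methoxybenzyl group to give the alcohol F5.
- PPh3, I2 and imidazole should give the iodide F6.
- N-heterocyclic-carbene-catalysed intramolecular alkylation of the aldehyde (thiazolium salt, Cs2CO3, dioxane, 80 °C) should give 9. The Breslow intermediate acts as acyl anion equivalent and displaces iodide, helped by the gem-disubstitution at C2.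

Step 2. Addition of the hindered tertiary alkoxide to the carbon flanked by bromine may be too slow, so that decomposition of the alkoxide or attack elsewhere competes. The fallback sets out from 3 and comes back at 11, carrying the carboxyl carbon at other oxidation levels:
- Alkoxide 5 and the more strongly activated 3-bromo-4-fluorobenzonitrile should give the nitrile F7.
- i-Bu2AlH (toluene, −78 °C, then aqueous tartaric acid) should give the aldehyde F8.
- The conditions of step 3 applied to F8 should give the chromanone aldehyde F9.
- Pinnick oxidation (NaClO2, NaH2PO4, 2-methyl-2-butene, t-BuOH/H2O) should give 11 without any base or acid treatment after C2 is set.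

Step 4. Lewis-acid-triggered cation–olefin reactions of the diene chain, or ring opening and reclosure at C2 with loss of enantiopurity, may accompany the ester cleavage. The fallback sets out from 6 and comes back at 11, moving the deprotection ahead of the stereo-defining step:
- Powdered KOH in THF at rt should cleave the tert-butyl benzoate of 6 to the acid F10 under purely basic conditions, where neither the polyene nor a stereocentre is at risk.
- The conditions of step 3 applied to F10 (CsOPiv 2.5 equiv, mesitylene/DMA) should give 11 directly after acidification.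

**Further compounds**

F1 | step 3 | (2S)-2-[(3E)-4,8-dimethylnona-3,7-dien-1-yl]-2-methyloxirane | CC(C)=CCC/C(C)=C/CC[C@@]1(C)CO1
F2 | step 3 | (2S,5E)-1-[(4-methoxyphenyl)methoxy]-2,6,10-trimethylundeca-5,9-dien-2-ol | CC(C)=CCC/C(C)=C/CC[C@@](O)(C)COCc1ccc(OC)cc1
F3 | step 3 | tert-butyl 3-bromo-4-{[(2S,5E)-1-[(4-methoxyphenyl)methoxy]-2,6,10-trimethylundeca-5,9-dien-2-yl]oxy}benzoate | CC(C)=CCC/C(C)=C/CC[C@@](Oc1ccc(C(=O)OC(C)(C)C)cc1Br)(C)COCc1ccc(OC)cc1
F4 | step 3 | tert-butyl 3-formyl-4-{[(2S,5E)-1-[(4-methoxyphenyl)methoxy]-2,6,10-trimethylundeca-5,9-dien-2-yl]oxy}benzoate | CC(C)=CCC/C(C)=C/CC[C@@](Oc1ccc(C(=O)OC(C)(C)C)cc1C=O)(C)COCc1ccc(OC)cc1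
F5 | step 3 | tert-butyl 3-formyl-4-{[(2S,5E)-1-hydroxy-2,6,10-trimethylundeca-5,9-dien-2-yl]oxy}benzoate | CC(C)=CCC/C(C)=C/CC[C@@](Oc1ccc(C(=O)OC(C)(C)C)cc1C=O)(C)CO
F6 | step 3 | tert-butyl 3-formyl-4-{[(2S,5E)-1-iodo-2,6,10-trimethylundeca-5,9-dien-2-yl]oxy}benzoate | CC(C)=CCC/C(C)=C/CC[C@@](Oc1ccc(C(=O)OC(C)(C)C)cc1C=O)(C)CI
F7 | step 2 | 3-bromo-4-{[(5E)-2,6,10-trimethylundeca-5,9-dien-2-yl]oxy}benzonitrile | CC(C)=CCC/C(C)=C/CCC(C)(C)Oc1ccc(C#N)cc1Br
F8 | step 2 | 3-bromo-4-{[(5E)-2,6,10-trimethylundeca-5,9-dien-2-yl]oxy}benzaldehyde | CC(C)=CCC/C(C)=C/CCC(C)(C)Oc1ccc(C=O)cc1Br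
F9 | step 2 | (2S)-2-[(3E)-4,8-dimethylnona-3,7-dien-1-yl]-2-methyl-4-oxochromane-6-carbaldehyde | CC(C)=CCC/C(C)=C/CC[C@@]1(C)CC(=O)c2cc(C=O)ccc2O1
F10 | step 4 | 3-bromo-4-{[(5E)-2,6,10-trimethylundeca-5,9-dien-2-yl]oxy}benzoic acid | CC(C)=CCC/C(C)=C/CCC(C)(C)Oc1ccc(C(=O)O)cc1Br
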